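**Retrosynthetic overview**
1. The only ring is bought as 2,5-dihydroxy-1,4-benzoquinone 1; no ring is formed and no protecting group is used.
2. PhI(OAc)2 2 turns the C3 enol carbon of 1, natively a donor carbon, into an acceptor (enolonium-type, a2) carbon in the phenyliodonium ylide 3.
3. 1-Hexadecene 4 and 9-BBN 5 give the nucleophilic hexadecyl donor 6 in the flask.
4. Key disconnection: the ring C3–chain C1' bond of target 7 = polarity-reversed C3 of 3 + alkyl donor 6, joined under palladium catalysis, so two natively nucleophilic carbons are coupled.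

Assumption: the target has no stereocentre and no stereogenic double bond, so there is no enantiomer to select; it is made as the achiral 2,5-dihydroxy-1,4-benzoquinone tautomer drawn.

**Step 1**
Reactants: 1 2,5-dihydroxy-1,4-benzoquinone; 2 (diacetoxyiodo)benzene
Product: 3 4-hydroxy-3,6-dioxo-2-(phenyliodonio)cyclohexa-1,4-dien-1-olate (mono phenyliodonium ylide of 1)
Conditions: 2 (1.0 equiv) added in portions to 1 (1.2 equiv), MeOH/CH2Cl2, 0 °C to rt, 2 h, dark; filter the precipitated zwitterion, wash with CH2Cl2, store cold
Reagents that add atoms: none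
Why: Ligand exchange of the acidic enol (a vinylogous carboxylic acid) at trivalent iodine with loss of two acetic acid molecules gives the C3-bound zwitterion (iodonium ylide formation from a cyclic 1,3-dicarbonyl-type enol); the iodonio group deactivates the second enol so one equivalent should stop at the mono-ylide, and no stereocentre is formed.

**Step 2**
Reactants: 4 1-hexadecene; 5 9-borabicyclo[3.3.1]nonane; 3 4-hydroxy-3,6-dioxo-2-(phenyliodonio)cyclohexa-1,4-dien-1-olate
Product: 7 3-hexadecyl-2,5-dihydroxy-1,4-benzoquinone, via B-hexadecyl-9-BBN 6 (not isolated)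
Conditions: (i) 4 (1.5 equiv), 5 (0.5 M in THF, 1.4 equiv), 0 °C to rt, 4 h; (ii) 3 (1.0 equiv), PdCl2(dppf) (5 mol%; dppf = 1,1'-bis(diphenylphosphino)ferrocene), 3 M aq K3PO4 (3 equiv), degassed DMF/THF, rt, 12 h, Ar, dark; then 1 M HCl
Reagents that add atoms: none
Why: Proposed new method: 9-BBN hydroborates the terminal alkene anti-Markovnikov to 6, and ylide 3 then serves as the electrophile of a B-alkyl Suzuki–Miyaura coupling. Zerovalent palladium inserts into the C3–I bond with iodobenzene as leaving group; the resulting enolate of divalent palladium (its oxygen can bind boron, as in the oxo-palladium transmetalation pathway) takes the primary alkyl from the phosphate-activated borate, and dppf favours reductive elimination over β-hydride elimination. The closest known reactions are palladium-catalysed couplings of hydroxyquinone phenyliodonium ylides with arylboronic acids and B-alkyl Suzuki couplings of 9-BBN alkyls with vinyl or aryl iodides and iodonium salts; no stereocentre is formed.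

**Compound list**
1 | 2,5-dihydroxy-1,4-benzoquinone | O=C1C=C(O)C(=O)C=C1O | starting material
2 | (diacetoxyiodo)benzene [PhI(OAc)2] | CC(=O)OI(OC(C)=O)c1ccccc1 | starting material
3 | 4-hydroxy-3,6-dioxo-2-(phenyliodonio)cyclohexa-1,4-dien-1-olate | [O-]C1=C([I+]c2ccccc2)C(=O)C(O)=CC1=O | intermediate
4 | 1-hexadecene | CCCCCCCCCCCCCCC=C | starting material
5 | 9-borabicyclo[3.3.1]nonane (9-BBN, sold as dimer or THF solution) | B1C2CCCC1CCC2 | starting material
6 | B-hexadecyl-9-borabicyclo[3.3.1]nonane | CCCCCCCCCCCCCCCCB1C2CCCC1CCC2 | intermediate (not isolated)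
7 | 3-hexadecyl-2,5-dihydroxy-1,4-benzoquinone (CNP0283865.0) | CCCCCCCCCCCCCCCCC1=C(O)C(=O)C=C(O)C1=O | target

**Step count and risks**
Total step count: 2. Longest linear sequence: 2 steps (1 → 3 → 7); the alkyl branch (4 + 5 → 6) is made in the flask within step 2.

The route has only two steps, so the ranking covers both and treats the two separate failure modes of step 2 as the first and third entries.

Most likely to fail, first: step 2, the coupling on ylide 3. Palladium may transfer phenyl instead of the quinonyl carbon, or base may trigger ring contraction of 3. The fallback keeps an acceptor carbon at C3 but replaces the iodine ylide by a bromoquinone with masked oxygens. It sets out from 1: MeOH with catalytic H2SO4 at reflux gives 2,5-dimethoxy-1,4-benzoquinone F1. Br2 (1.0 equiv) with NaOAc in AcOH gives 3-bromo-2,5-dimethoxy-1,4-benzoquinone F2. B-alkyl Suzuki coupling of F2 with borane 6 (made as in step 2; PdCl2(dppf), K3PO4, THF/DMF/H2O, 50 °C) gives 3-hexadecyl-2,5-dimethoxy-1,4-benzoquinone F3. NaOH in aqueous EtOH, then HCl, cleaves both vinylogous esters and the fallback comes back to the route at 7.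

Second: step 1, mono-ylide formation. A bis-ylide, poor solubility of 1, or decomposition of 3 on isolation could spoil it. The fallback abandons the iodine chemistry for an organocatalytic three-component reductive alkylation. It sets out from 1: hexadecanal, diethyl 2,6-dimethyl-1,4-dihydropyridine-3,5-dicarboxylate (Hantzsch ester) and catalytic L-proline in CH2Cl2 at rt. Knoevenagel condensation gives 3-hexadecylidene-5-hydroxycyclohex-5-ene-1,2,4-trione F4, which is reduced in the flask by conjugate hydride transfer, and the fallback comes back to the route at 7.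

Third: step 2, alkyl transfer from 6. The sp3 borate may transmetalate slowly, or β-hydride elimination from the hexadecyl–palladium intermediate may return 1 and hexadecene. The fallback uses an sp2 boron partner without this problem and then hydrogenates. It sets out from 3. Hydroboration of 1-hexadecyne with pinacolborane (catalytic Cp2Zr(H)Cl) gives 2-[(E)-hexadec-1-en-1-yl]-4,4,5,5-tetramethyl-1,3,2-dioxaborolane F5. Coupling of F5 with 3 (Pd(PPh3)4, K3PO4, DMF/H2O, rt) gives 3-[(E)-hexadec-1-en-1-yl]-2,5-dihydroxy-1,4-benzoquinone F6. H2 over palladium on carbon (Pd/C) in EtOAc reduces the alkene and the quinone to 3-hexadecylbenzene-1,2,4,5-tetrol F7, and stirring in air re-oxidises it, so the fallback comes back to the route at 7.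

**Further compounds**
F1 | step 2 | 2,5-dimethoxy-1,4-benzoquinone | COC1=CC(=O)C(OC)=CC1=O
F2 | step 2 | 3-bromo-2,5-dimethoxy-1,4-benzoquinone | COC1=CC(=O)C(OC)=C(Br)C1=O
F3 | step 2 | 3-hexadecyl-2,5-dimethoxy-1,4-benzoquinone | CCCCCCCCCCCCCCCCC1=C(OC)C(=O)C=C(OC)C1=O
F4 | step 1 | 3-hexadecylidene-5-hydroxycyclohex-5-ene-1,2,4-trione | CCCCCCCCCCCCCCCC=C1C(=O)C(=O)C=C(O)C1=O
F5 | step 2 | 2-[(E)-hexadec-1-en-1-yl]-4,4,5,5-tetramethyl-1,3,2-dioxaborolane | CCCCCCCCCCCCCC/C=C/B1OC(C)(C)C(C)(C)O1
F6 | step 2 | 3-[(E)-hexadec-1-en-1-yl]-2,5-dihydroxy-1,4-benzoquinone | CCCCCCCCCCCCCC/C=C/C1=C(O)C(=O)C=C(O)C1=O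
F7 | step 2 | 3-hexadecylbenzene-1,2,4,5-tetrol | CCCCCCCCCCCCCCCCc1c(O)c(O)cc(O)c1O
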